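## Analysis of the target

Target 20 is pentacyclic. Ring A is a cyclohexene with a vinylic methyl group. Ring B is a seven-membered enol lactone whose enol carbon is exocyclic to ring A, so rings A and B share a 1-acyloxy-1,3-diene. Ring C is a tetrasubstituted benzene, ring D a 1,4-quinone, and ring E an N–H 3,4-dihydro-2H-1,4-thiazine 1,1-dioxide fused to the quinone C=C. Rings C–E are numbered as a naphtho[2,3-b][1,4]thiazine: S1, C2, C3, N4, C4a, C5, C5a, C6–C9, C9a, C10, C10a. Ring A is attached at C7 and the lactone carbonyl at C8.

The only stereocentre is the quaternary carbon shared by rings A and B. It carries a methyl group, C7 of ring C, a ring CH2 and the enol-bearing sp2 carbon of ring A, and it is (S) (priorities: enol-bearing carbon > aryl > CH2 > CH3). There is no relative stereochemistry to control.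

The sensitive groups are the dienol ester (hydrolysis, nucleophiles, double-bond migration), the quinone (nucleophiles, reductants) and the acidic vinylogous sulfonamide N–H. Ring B therefore has to be closed last.

Two things make the synthesis hard. The first is an all-carbon quaternary centre on an arene, ortho to a carboxyl group. The second is the placement of nitrogen and sulfur: C4a (nitrogen) lies next to C5, whose ring C neighbour C5a is para to C8, while C10a (sulfur) lies next to C10. The two quinone carbons differ only through these remote groups, so adding an aminosulfinate to a preformed quinone would not distinguish them.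

The strategy rests on the four-carbon unit C5–C4a–C10a–C10, which carries O, N, S and O. This is the carbon skeleton of squaric acid with ring E already attached. It can be joined to ring C first through C5 and then through C10.

## Retrosynthetic reasoning

**Ring B and the protecting groups (20 ⇒ 18).** The enol ester C–O bond between the carboxyl oxygen and the exocyclic CH is cut first, because the dienol lactone is the most fragile part of 20. The acid is stored as a tert-butyl ester, the enol as a methyl dienol ether and the nitrogen as a tert-butyl carbamate, giving quinone 18. One acid treatment has to remove both tert-butyl groups and exchange methoxy for acyloxy at the dienol carbon. The free acid 19 is the expected intermediate.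

**Oxidation level (18 ⇒ 17).** The quinone is taken back to hydroquinone 17, the direct product of the ring-forming step. The forward step needs a neutral oxidant that leaves the dienol ether alone.

**Ring D (17 ⇒ 15 via 16).** The C10–C9a bond is cut and C10 is reconnected to C5. This gives the 4-aryl-4-hydroxycyclobutenone 15, in which ring E is already fused to the four-membered ring. The disconnection is made here because it turns the nitrogen/sulfur problem into a constitutional feature of a small ring: the carbinol carbon (future C5) is the one next to the nitrogen-bearing carbon. The forward reaction is a thermal ring opening to dienylketene 16 and closure onto ring C. It must choose the ortho carbon remote from the ring A substituent.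

**Union of the fragments (15 ⇒ 7 + 13).** The C5–C5a bond is cut between aryl bromide 7 (as arylmagnesium 14) and the N-Boc thiazine-fused cyclobutenedione 13. The route is convergent at this point, with two fragments of similar size. The addition must go to the carbonyl next to the nitrogen-bearing carbon, which is the only carbonyl of 13 that is not a vinylogous carbamate.

**Ring E (13 ⇒ 12 ⇒ 9 + 10, 9 ⇒ 8).** The C–N and C–S bonds of ring E are cut back to squaric dichloride 9 and hypotaurine 10. Because 9 is symmetric, either order of attack gives the same bicycle 12, via 11. Compound 9 comes from squaric acid 8. Carbamate formation on 12 removes the acidic N–H before the organometallic step.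

**The enol carbon (7 ⇒ 6).** The exocyclic C=C is cut to enone 6 and a one-carbon methoxymethylene unit (Wittig reaction). The dienol ether survives bases and organometallics and carries the aldehyde oxidation level needed for ring B.

**Ring A unsaturation and the quaternary centre (6 ⇒ 4 ⇒ 2 + 3, 2 ⇒ 1).** The ring double bond is removed to give ketone 4. The aryl–C(quaternary) bond is then cut to aryl iodide 2 and 2,6-dimethylcyclohexanone 3. In 3 both α-carbons already carry methyl groups, so there is no regiochemical question and the catalyst sets the stereocentre. The iodide is used for this coupling and the bromide is kept for the later metalation. Ester 2 comes from acid 1.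

## Alternatives that were turned down

**Alternative 1: dearomative Robinson annulation.**
- Disconnection: ring A is opened at the quaternary carbon–CH2 bond and at its enone double bond, back to 7-bromo-4-methoxy-1-methylnaphthalen-2-ol A1 and pent-1-en-3-one A2. Ring B starts as the second carbocycle of a naphthalene.
- Forward key step: under a chiral quaternary ammonium salt and hydroxide, C1 of A1 adds to A2 with loss of aromaticity, and aldol condensation in the same flask closes ring A to give tricyclic dienone A3.
- For: two C–C bonds, ring A and the quaternary stereocentre form in one operation, with the arene already attached. No hindered aryl–carbon coupling is needed. On this point it is stronger than the chosen route, whose arylation (step 2) is its least secure early step.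
- Against: in A3 ring B is a six-membered carbocyclic enol ether, so the lactone oxygen must be inserted later by oxidative ring expansion next to alkenes. Ring A carries a carbonyl that must be removed with transposition of the double bond. Rings D and E must still be grown from one bromide, and a hetero-annulation onto a finished quinone gives no control over nitrogen and sulfur. Ion-pair control of a naphthoxide Michael addition also has to compete with O-alkylation and the uncatalysed reaction.
- Comparison: the key step is efficient, but many redox and ring-editing steps follow it. The chosen route offers a convergent assembly in which rings D and E arrive with fixed regiochemistry.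

**Alternative 2: ortho-quinodimethane cycloaddition to build ring C.**
- Disconnection: ring C is cut at the two bonds joining its benzylic CH2 carbons to an alkyne, back to 2,3-bis(bromomethyl)-1,4-dimethoxybenzene A4 and alkynoate A5, which carries ring A.
- Forward key step: iodide-induced 1,4-elimination from A4 gives the ortho-quinodimethane, which adds across the triple bond of A5 to give 1,4-dihydronaphthalene A6.
- For: the diene is symmetric, so the cycloaddition has no regiochemical issue. The ester ends up ortho to ring A by construction. Ring C grows from a quaternary carbon that already exists, so this route also avoids the hindered arylation.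
- Against: the key step creates no stereocentre, so A5 with its quaternary propargylic carbon must first be made as a single enantiomer, which is at least as hard as the ketone arylation. The alkyne sits next to that quaternary carbon and must intercept a short-lived diene that readily dimerises. After aromatisation and oxidative demethylation, ring E has to be added to a quinone whose two CH positions differ only through remote groups, so a mixture of nitrogen/sulfur isomers is expected. The oxidations also have to tolerate the enal.
- Comparison: it matches the chosen route on the ortho relationship and beats it on the aryl–carbon bond. It loses on stereocentre supply and on the defining regiochemical problem.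

**Alternative 3: asymmetric Diels–Alder reaction of a 2-arylacrolein.**
- Disconnection: ring A is cut at the two bonds to the acrolein carbons, back to 2-(naphthyl)acrolein A7 and silyloxy diene A8.
- Forward key step: a triflimide-activated chiral B-aryl oxazaborolidine catalyses the cycloaddition to give cycloadduct A9.
- For: 2-substituted acroleins are privileged dienophiles for this catalyst class, and the facial selectivity follows a well-understood model. It is the most secure way among the four to an aryl-bearing quaternary stereocentre. The trimethoxynaphthalene in A7 has a methoxy group on the carbon destined for nitrogen, so a later amine substitution would also fix the heteroatom positions. On both points it equals or beats the chosen route.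
- Against: the quaternary carbon of A9 carries a formyl group where 20 has methyl, so a neopentyl aldehyde must be fully deoxygenated over several steps. The silyloxy carbon must be oxidised to the ketone and then homologated by one carbon, which leads to the same hindered methoxymethylenation as in the chosen route. A7 requires a fully substituted naphthalene made in a linear sequence. The electron-rich arene must be oxidised to the quinone next to the dienol unit, and ring E is still added at the end.
- Comparison: stereocontrol is better, but the route is longer and linear. The chosen route forms rings D and E in one thermal step from two fragments and accepts a less certain arylation in exchange.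

Key step: step 9

## Route

Assumption: the BINAP enantiomer in step 2 is the one that delivers the configuration drawn for 4; the first run shows the sense of induction.

Assumption: the enol ether of 7 and later compounds is an E/Z mixture and 15 is a mixture of carbinol epimers; both elements disappear later and are not controlled.

Step 1
Reactants: 1 4-bromo-2-iodobenzoic acid
Product: 2 tert-butyl 4-bromo-2-iodobenzoate
Conditions: Cl3CC(=NH)OtBu (2 equiv.), CH2Cl2/cyclohexane, rt
Reagents that add atoms: tert-butyl 2,2,2-trichloroacetimidate, CC(C)(C)OC(=N)C(Cl)(Cl)Cl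
Why: Acid-promoted tert-butyl transfer from the trichloroacetimidate esterifies the hindered ortho-iodo acid without touching either halogen. The tert-butyl ester is chosen because it survives alkoxide, amide bases and Grignard reagents and is removed in the last step.

Step 2
Reactants: 2 tert-butyl 4-bromo-2-iodobenzoate; 3 2,6-dimethylcyclohexanone (cis/trans mixture)
Product: 4 tert-butyl 4-bromo-2-[(1S)-1,3-dimethyl-2-oxocyclohexyl]benzoate (epimers at the CH–CH3 carbon)
Conditions: Pd2(dba)3 (2.5 mol %), BINAP (6 mol %, enantiomer chosen for the required 1S configuration), NaOtBu (1.3 equiv.), toluene, 60 °C; 2 in slight excess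
Reagents that add atoms: none
Why: Palladium-catalysed asymmetric α-arylation of a ketone enolate: zerovalent palladium inserts into C–I in preference to C–Br, the tetrasubstituted sodium enolate of 3 (both α-carbons equivalent) replaces iodide on palladium, and C–C reductive elimination inside the chiral bisphosphine pocket sets the quaternary carbon. The second methyl-bearing carbon forms as an epimer mixture, which is harmless because it becomes sp2 in step 3; tert-butoxide cannot cleave the tert-butyl ester.

Step 3
Reactants: 4 tert-butyl 4-bromo-2-[(1S)-1,3-dimethyl-2-oxocyclohexyl]benzoate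
Product: 6 tert-butyl 4-bromo-2-[(1S)-1,3-dimethyl-2-oxocyclohex-3-en-1-yl]benzoate, via trimethylsilyl enol ether 5 (not isolated)
Conditions: LiN(iPr)2, THF, −78 °C; Me3SiCl, −78 to 0 °C; then Pd(OAc)2 (1.1 equiv.), MeCN, rt to 40 °C
Reagents that add atoms: none
Why: Saegusa–Ito oxidation: the only enolisable position of 4 is the methyl-bearing α-carbon, so a single silyl enol ether forms, and Pd(OAc)2 gives the palladium enolate, which loses β-hydride from the ring CH2 to give the conjugated endocyclic enone. The quaternary centre has no α-hydrogen and cannot epimerise.

Step 4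
Reactants: 6 tert-butyl 4-bromo-2-[(1S)-1,3-dimethyl-2-oxocyclohex-3-en-1-yl]benzoate
Product: 7 tert-butyl 4-bromo-2-[(1S)-2-(methoxymethylidene)-1,3-dimethylcyclohex-3-en-1-yl]benzoate (E/Z mixture)
Conditions: Ph3P(CH2OMe)Cl (4 equiv.), KN(SiMe3)2, THF, 0 to 50 °C
Reagents that add atoms: (methoxymethyl)triphenylphosphonium chloride, COC[P+](c1ccccc1)(c1ccccc1)c1ccccc1.[Cl-]
Why: Wittig methoxymethylenation: the small, non-stabilised ylide adds 1,2 to the hindered enone carbonyl and the oxaphosphetane collapses to the dienol ether. The ester and the aryl bromide are inert to the ylide, and the enol ether geometry is not needed.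

Step 5
Reactants: 8 squaric acid
Product: 9 3,4-dichlorocyclobut-3-ene-1,2-dione
Conditions: (COCl)2 (2.2 equiv.), DMF (cat.), CH2Cl2, reflux
Reagents that add atoms: oxalyl chloride, ClC(=O)C(Cl)=O
Why: Vilsmeier-type activation converts both vinylogous acid hydroxyl groups into chlorides; this is the standard preparation of this vinylogous acid chloride.

Step 6
Reactants: 9 3,4-dichlorocyclobut-3-ene-1,2-dione; 10 hypotaurine
Product: 12 2-thia-5-azabicyclo[4.2.0]oct-1(6)-ene-7,8-dione 2,2-dioxide, via aminochlorocyclobutenedione sulfinate 11 (not isolated)
Conditions: iPr2NEt (3 equiv.), DMF, −30 °C to rt, slow addition of 9 in MeCN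
Reagents that add atoms: none
Why: Two addition–elimination substitutions at the equivalent chloro-bearing carbons: the amine substitutes first (11), then the sulfinate, reacting at sulfur as sulfinates do with β-chloro enones, closes the six-membered ring as the sulfone. Because 9 is symmetric there is no regiochemical question, and the product is stabilised as a push–pull enaminone.

Step 7
Reactants: 12 2-thia-5-azabicyclo[4.2.0]oct-1(6)-ene-7,8-dione 2,2-dioxide
Product: 13 tert-butyl 7,8-dioxo-2-thia-5-azabicyclo[4.2.0]oct-1(6)-ene-5-carboxylate 2,2-dioxide
Conditions: Boc2O (1.2 equiv.), DMAP (10 mol %), MeCN, rt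
Reagents that add atoms: di-tert-butyl dicarbonate, CC(C)(C)OC(=O)OC(=O)OC(C)(C)C
Why: DMAP-catalysed acylation of the acidic vinylogous amide N–H, as for lactams and sulfonamides. The carbamate removes the acidic proton before the Grignard addition and is cleaved by acid in step 11.

Step 8
Reactants: 7 tert-butyl 4-bromo-2-[(1S)-2-(methoxymethylidene)-1,3-dimethylcyclohex-3-en-1-yl]benzoate; 13 tert-butyl 7,8-dioxo-2-thia-5-azabicyclo[4.2.0]oct-1(6)-ene-5-carboxylate 2,2-dioxide
Product: 15 tert-butyl 7-{4-(tert-butoxycarbonyl)-3-[(1S)-2-(methoxymethylidene)-1,3-dimethylcyclohex-3-en-1-yl]phenyl}-7-hydroxy-8-oxo-2-thia-5-azabicyclo[4.2.0]oct-1(6)-ene-5-carboxylate 2,2-dioxide (carbinol epimers), via arylmagnesium chloride 14 (not isolated)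
Conditions: iPrMgCl·LiCl (1.05 equiv.), THF, −10 to 0 °C; then cannulation into 13 (1.2 equiv.), THF, −78 °C; aq. NH4Cl
Reagents that add atoms: none
Why: Bromine–magnesium exchange with iPrMgCl·LiCl tolerates a tert-butyl benzoate, and the arylmagnesium adds 1,2 to C7=O of 13, the ketone-like carbonyl conjugated with the sulfonyl-bearing carbon. C8=O is deactivated as a vinylogous carbamate, in line with the known preference of organometallics for the non-vinylogous carbonyl of unsymmetrical squaric acid derivatives. The new carbinol centre is uncontrolled and becomes sp2 in step 9.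

Step 9
Reactants: 15 tert-butyl 7-{4-(tert-butoxycarbonyl)-3-[(1S)-2-(methoxymethylidene)-1,3-dimethylcyclohex-3-en-1-yl]phenyl}-7-hydroxy-8-oxo-2-thia-5-azabicyclo[4.2.0]oct-1(6)-ene-5-carboxylate 2,2-dioxide
Product: 17 di-tert-butyl 5,10-dihydroxy-7-[(1S)-2-(methoxymethylidene)-1,3-dimethylcyclohex-3-en-1-yl]-2,3-dihydro-4H-naphtho[2,3-b][1,4]thiazine-4,8-dicarboxylate 1,1-dioxide, via dienylketene 16 (not isolated)
Conditions: toluene (0.01 M, degassed), 110 °C
Reagents that add atoms: none
Why: Moore ring expansion: thermal conrotatory four-electron opening of the cyclobutenone breaks the bond between the carbonyl carbon and the carbinol carbon, and the hydroxyl group rotates outward, as donors on that carbon do, so the aryl group ends up cis to the ketene in 16. The ketene carbon then bonds to an aryl ortho carbon in a six-electron disrotatory electrocyclisation, which closes ring D as a cyclohexadienone that tautomerises to hydroquinone 17; release of ring strain and aromatisation drive the step. The closest known reaction type is the thermolysis of 4-aryl-4-hydroxycyclobutenones derived from squaric acid to naphthohydroquinones, including amino-substituted cases. No stereocentre is formed, and the carbinol configuration is lost. The nitrogen/sulfur placement is already fixed in 15, because the aryl-bearing carbinol carbon is the one next to the nitrogen-bearing carbon. The remaining selectivity is between the two ortho carbons of the aryl group: the one flanked by the quaternary ring A substituent is shielded by that tertiary alkyl group, and closure there would create a peri clash, so closure should occur at the ortho carbon para to it. High dilution in degassed toluene limits capture of the ketene by outside nucleophiles.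

Step 10
Reactants: 17 di-tert-butyl 5,10-dihydroxy-7-[(1S)-2-(methoxymethylidene)-1,3-dimethylcyclohex-3-en-1-yl]-2,3-dihydro-4H-naphtho[2,3-b][1,4]thiazine-4,8-dicarboxylate 1,1-dioxide
Product: 18 di-tert-butyl 7-[(1S)-2-(methoxymethylidene)-1,3-dimethylcyclohex-3-en-1-yl]-5,10-dioxo-2,3,5,10-tetrahydro-4H-naphtho[2,3-b][1,4]thiazine-4,8-dicarboxylate 1,1-dioxide
Conditions: Ag2O (3 equiv.), MgSO4, CH2Cl2, rt, dark
Reagents that add atoms: none
Why: Two-electron oxidation of the hydroquinone by Ag2O under neutral, anhydrous conditions gives the quinone without affecting the acid-sensitive dienol ether or the carbamate.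

Step 11
Reactants: 18 di-tert-butyl 7-[(1S)-2-(methoxymethylidene)-1,3-dimethylcyclohex-3-en-1-yl]-5,10-dioxo-2,3,5,10-tetrahydro-4H-naphtho[2,3-b][1,4]thiazine-4,8-dicarboxylate 1,1-dioxide
Product: 20 target: (S)-configured pentacycle of ring A (methylcyclohexene), ring B (seven-membered enol lactone), ring C (benzene), ring D (1,4-quinone) and ring E (N–H 1,4-thiazine 1,1-dioxide), via amino acid 19 (not isolated)
Conditions: CF3CO2H/CH2Cl2 (1:2), 4 Å molecular sieves, 0 °C to rt; evaporation from toluene
Reagents that add atoms: none
Why: Acidolysis removes the Boc group and the tert-butyl ester to give 19. Protonation of the dienol ether then gives an oxocarbenium ion that the neighbouring carboxylic acid captures in a seven-membered ring, and loss of methanol with deprotonation restores the conjugated diene as the enol lactone (acid-catalysed transacetalisation–elimination). The quaternary stereocentre has no adjacent hydrogen and is untouched, and the aminoquinone nitrogen is a non-basic vinylogous amide that stays free.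

## Compound list

1 | 4-bromo-2-iodobenzoic acid | OC(=O)c1ccc(Br)cc1I | starting material
2 | tert-butyl 4-bromo-2-iodobenzoate | CC(C)(C)OC(=O)c1ccc(Br)cc1I | intermediate
3 | 2,6-dimethylcyclohexanone | CC1CCCC(C)C1=O | starting material
4 | tert-butyl 4-bromo-2-[(1S)-1,3-dimethyl-2-oxocyclohexyl]benzoate | CC1CCC[C@@](C)(c2cc(Br)ccc2C(=O)OC(C)(C)C)C1=O | intermediate
5 | tert-butyl 4-bromo-2-[(1S)-1,3-dimethyl-2-(trimethylsilyloxy)cyclohex-2-en-1-yl]benzoate | CC=1CCC[C@@](C)(c2cc(Br)ccc2C(=O)OC(C)(C)C)C=1O[Si](C)(C)C | intermediate
6 | tert-butyl 4-bromo-2-[(1S)-1,3-dimethyl-2-oxocyclohex-3-en-1-yl]benzoate | CC1=CCC[C@@](C)(c2cc(Br)ccc2C(=O)OC(C)(C)C)C1=O | intermediate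
7 | tert-butyl 4-bromo-2-[(1S)-2-(methoxymethylidene)-1,3-dimethylcyclohex-3-en-1-yl]benzoate | COC=C1C(C)=CCC[C@@]1(C)c1cc(Br)ccc1C(=O)OC(C)(C)C | intermediate
8 | squaric acid | O=C1C(O)=C(O)C1=O | starting material
9 | 3,4-dichlorocyclobut-3-ene-1,2-dione | O=C1C(Cl)=C(Cl)C1=O | intermediate
10 | hypotaurine | NCCS(=O)O | starting material
11 | 3-chloro-4-[(2-sulfinoethyl)amino]cyclobut-3-ene-1,2-dione | O=C1C(=O)C(NCCS(=O)O)=C1Cl | intermediate
12 | 2-thia-5-azabicyclo[4.2.0]oct-1(6)-ene-7,8-dione 2,2-dioxide | O=C1C(=O)C2=C1NCCS2(=O)=O | intermediate
13 | tert-butyl 7,8-dioxo-2-thia-5-azabicyclo[4.2.0]oct-1(6)-ene-5-carboxylate 2,2-dioxide | CC(C)(C)OC(=O)N1CCS(=O)(=O)C2=C1C(=O)C2=O | intermediate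
14 | {4-(tert-butoxycarbonyl)-3-[(1S)-2-(methoxymethylidene)-1,3-dimethylcyclohex-3-en-1-yl]phenyl}magnesium chloride (LiCl complex) | COC=C1C(C)=CCC[C@@]1(C)c1cc([Mg]Cl)ccc1C(=O)OC(C)(C)C | intermediate
15 | tert-butyl 7-{4-(tert-butoxycarbonyl)-3-[(1S)-2-(methoxymethylidene)-1,3-dimethylcyclohex-3-en-1-yl]phenyl}-7-hydroxy-8-oxo-2-thia-5-azabicyclo[4.2.0]oct-1(6)-ene-5-carboxylate 2,2-dioxide | COC=C1C(C)=CCC[C@@]1(C)c1cc(ccc1C(=O)OC(C)(C)C)C1(O)C(=O)C2=C1N(C(=O)OC(C)(C)C)CCS2(=O)=O | intermediate
16 | dienylketene: tert-butyl 3-[aryl(hydroxy)methylidene]-2-(oxomethylidene)thiomorpholine-4-carboxylate 1,1-dioxide, aryl as in 15 | COC=C1C(C)=CCC[C@@]1(C)c1cc(ccc1C(=O)OC(C)(C)C)C(O)=C1N(C(=O)OC(C)(C)C)CCS(=O)(=O)C1=C=O | intermediate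
17 | di-tert-butyl 5,10-dihydroxy-7-[(1S)-2-(methoxymethylidene)-1,3-dimethylcyclohex-3-en-1-yl]-2,3-dihydro-4H-naphtho[2,3-b][1,4]thiazine-4,8-dicarboxylate 1,1-dioxide | COC=C1C(C)=CCC[C@@]1(C)c1cc2c(O)c3N(C(=O)OC(C)(C)C)CCS(=O)(=O)c3c(O)c2cc1C(=O)OC(C)(C)C | intermediate
18 | di-tert-butyl 7-[(1S)-2-(methoxymethylidene)-1,3-dimethylcyclohex-3-en-1-yl]-5,10-dioxo-2,3,5,10-tetrahydro-4H-naphtho[2,3-b][1,4]thiazine-4,8-dicarboxylate 1,1-dioxide | COC=C1C(C)=CCC[C@@]1(C)c1cc2C(=O)C3=C(C(=O)c2cc1C(=O)OC(C)(C)C)S(=O)(=O)CCN3C(=O)OC(C)(C)C | intermediate
19 | 7-[(1S)-2-(methoxymethylidene)-1,3-dimethylcyclohex-3-en-1-yl]-5,10-dioxo-3,4,5,10-tetrahydro-2H-naphtho[2,3-b][1,4]thiazine-8-carboxylic acid 1,1-dioxide | COC=C1C(C)=CCC[C@@]1(C)c1cc2C(=O)C3=C(C(=O)c2cc1C(=O)O)S(=O)(=O)CCN3 | intermediate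
20 | target CNP0348176.1, (S)-configured pentacyclic enol lactone thiazinoquinone (rings A–E as described) | CC1=CCC[C@]2(C)C1=COC(=O)c1cc3c(cc12)C(=O)C1=C(C3=O)S(=O)(=O)CCN1 | target

## Step count and least certain steps

Total: 11 steps. Longest linear sequence: 8 steps (1, 2, 3, 4, 8, 9, 10, 11); the cyclobutenedione branch (5, 6, 7) joins at step 8.

**Step 9 (key step).** Three things may go wrong: inward rotation of the hydroxyl group or capture of the ketene by that hydroxyl (leading towards a butenolide), thermal loss of the Boc group before ring opening, and a slow ring opening because the sulfonyl group makes the four-membered ring electron-poor. Fallback, setting out from 7 and returning at 20: the ring expansion is run on an alkoxy-substituted cyclobutenone, the best-precedented substrate class, and ring E is added afterwards. Arylmagnesium 14 (from 7 as in step 8) is added to 3-isopropoxycyclobut-3-ene-1,2-dione F1 (from commercial diisopropyl squarate with LiAlH(OtBu)3, then aqueous acid). Attack at the carbonyl next to the isopropoxy-bearing carbon gives hydroxycyclobutenone F2. Thermolysis in toluene should give the isopropoxy hydroquinone F3, and Ag2O the 2-isopropoxy-1,4-naphthoquinone F4, in which the alkoxy group marks the carbon that becomes C4a. Hypotaurine 10 in aqueous acetonitrile under air then replaces the isopropoxy group with its amine and adds its sulfinate to the neighbouring CH, with re-oxidation by air, to give the N–H thiazine dioxide quinone ester F5. The acid treatment of step 11 converts F5 into 20. This keeps the ring expansion and its regiochemical logic at the cost of two steps, and it also sidesteps the carbonyl selectivity needed in step 8.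

**Step 2.** C–C reductive elimination from a palladium enolate that must form a quaternary carbon next to an ortho-substituted aryl group is slow. This leaves room for β-hydride elimination (net reduction of 2), for eroded enantioselectivity, and for late insertion into the C–Br bond. Fallback, setting out from 2 and returning at 4: the quaternary centre is made by alkylation instead of arylation. 2-Methylcyclohexanone is arylated with 2 at its unhindered methylene carbon (Pd(OAc)2, bulky biaryl monophosphine, K3PO4) to give the 2-aryl-6-methylcyclohexanone F6. F6 is then methylated at the more acidic benzylic α-carbon with MeI under asymmetric phase-transfer catalysis (cinchona-derived quaternary ammonium salt, aqueous KOH/toluene, low temperature) to give 4.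

**Step 6.** The ambident sulfinate may attack through oxygen instead of sulfur, 9 may hydrolyse in the polar medium needed to dissolve the zwitterion, and intermolecular substitution may give oligomers. Fallback, setting out from 9 and returning at 13: 2-aminoethanethiol hydrochloride and Et3N condense with 9 to give the thiazine-fused dione F7 (sulfide oxidation level). Boc2O/DMAP gives carbamate F8. Sulfur is then oxidised with dimethyldioxirane in acetone, an oxidant chosen because peracids could attack the strained 1,2-dione, to give 13.

**Step 4.** The carbonyl is shielded by the quaternary carbon and the ortho-substituted aryl group. The basic ylide may deprotonate the γ-position instead of adding, or may decompose before it adds. Fallback, setting out from 6 and returning at 7: dimethylsulfonium methylide (from Me3S+ I− and KN(SiMe3)2), which is smaller than the phosphorus ylide, adds 1,2 to give spiro vinyl epoxide F9. BF3·OEt2 at low temperature induces a Meinwald rearrangement (opening to the allylic cation, hydride shift) to the β,γ-unsaturated aldehyde F10. Trimethyl orthoformate with pyridinium tosylate gives dimethyl acetal F11, and Me3SiOTf/iPr2NEt eliminates one methoxy group to give dienol ether 7.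

**Step 11.** Loss of methanol from the mixed acetal may be incomplete, traces of water may hydrolyse the oxocarbenium ion to the aldehyde, the ring A double bond may migrate through the allyl cation, and tert-butyl cations may alkylate the diene. Fallback, setting out from 18 and returning at 20: aqueous CF3CO2H is used deliberately to remove both tert-butyl groups and hydrolyse the enol ether, giving the conjugated aldehyde acid F12. The acid is then activated as a mixed anhydride (2,4,6-trichlorobenzoyl chloride, Et3N), and DMAP/Et3N generate the dienolate of the enal by γ-deprotonation. Intramolecular O-acylation of the dienolate closes the seven-membered enol lactone 20.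

## Further compounds

F1 | step 9 | 3-isopropoxycyclobut-3-ene-1,2-dione | CC(C)OC1=CC(=O)C1=O
F2 | step 9 | tert-butyl 4-(1-hydroxy-2-isopropoxy-4-oxocyclobut-2-en-1-yl)-2-[(1S)-2-(methoxymethylidene)-1,3-dimethylcyclohex-3-en-1-yl]benzoate | COC=C1C(C)=CCC[C@@]1(C)c1cc(ccc1C(=O)OC(C)(C)C)C1(O)C(OC(C)C)=CC1=O
F3 | step 9 | tert-butyl 5,8-dihydroxy-6-isopropoxy-3-[(1S)-2-(methoxymethylidene)-1,3-dimethylcyclohex-3-en-1-yl]naphthalene-2-carboxylate | COC=C1C(C)=CCC[C@@]1(C)c1cc2c(O)c(OC(C)C)cc(O)c2cc1C(=O)OC(C)(C)C
F4 | step 9 | tert-butyl 6-isopropoxy-3-[(1S)-2-(methoxymethylidene)-1,3-dimethylcyclohex-3-en-1-yl]-5,8-dioxo-5,8-dihydronaphthalene-2-carboxylate | COC=C1C(C)=CCC[C@@]1(C)c1cc2C(=O)C(OC(C)C)=CC(=O)c2cc1C(=O)OC(C)(C)C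
F5 | step 9 | tert-butyl 7-[(1S)-2-(methoxymethylidene)-1,3-dimethylcyclohex-3-en-1-yl]-5,10-dioxo-3,4,5,10-tetrahydro-2H-naphtho[2,3-b][1,4]thiazine-8-carboxylate 1,1-dioxide | COC=C1C(C)=CCC[C@@]1(C)c1cc2C(=O)C3=C(C(=O)c2cc1C(=O)OC(C)(C)C)S(=O)(=O)CCN3
F6 | step 2 | tert-butyl 4-bromo-2-(3-methyl-2-oxocyclohexyl)benzoate (racemic, epimer mixture) | CC1CCCC(c2cc(Br)ccc2C(=O)OC(C)(C)C)C1=O
F7 | step 6 | 2-thia-5-azabicyclo[4.2.0]oct-1(6)-ene-7,8-dione | O=C1C(=O)C2=C1NCCS2
F8 | step 6 | tert-butyl 7,8-dioxo-2-thia-5-azabicyclo[4.2.0]oct-1(6)-ene-5-carboxylate | CC(C)(C)OC(=O)N1CCSC2=C1C(=O)C2=O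
F9 | step 4 | tert-butyl 4-bromo-2-[(4S)-4,8-dimethyl-1-oxaspiro[2.5]oct-7-en-4-yl]benzoate (spiro carbon epimers) | CC1=CCC[C@@](C)(c2cc(Br)ccc2C(=O)OC(C)(C)C)C13CO3
F10 | step 4 | tert-butyl 4-bromo-2-[(1R)-2-formyl-1,3-dimethylcyclohex-3-en-1-yl]benzoate (epimers at the formyl-bearing carbon) | CC1=CCC[C@@](C)(c2cc(Br)ccc2C(=O)OC(C)(C)C)C1C=O
F11 | step 4 | tert-butyl 4-bromo-2-[(1R)-2-(dimethoxymethyl)-1,3-dimethylcyclohex-3-en-1-yl]benzoate (epimers at the acetal-bearing carbon) | CC1=CCC[C@@](C)(c2cc(Br)ccc2C(=O)OC(C)(C)C)C1C(OC)OC
F12 | step 11 | 7-[(1S)-2-formyl-1,3-dimethylcyclohex-2-en-1-yl]-5,10-dioxo-3,4,5,10-tetrahydro-2H-naphtho[2,3-b][1,4]thiazine-8-carboxylic acid 1,1-dioxide | O=CC1=C(C)CCC[C@@]1(C)c1cc2C(=O)C3=C(C(=O)c2cc1C(=O)O)S(=O)(=O)CCN3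
A1 | alternative 1 | 7-bromo-4-methoxy-1-methylnaphthalen-2-ol | COc1cc(O)c(C)c2cc(Br)ccc12
A2 | alternative 1 | pent-1-en-3-one | CCC(=O)C=C
A3 | alternative 1 | 6-bromo-9-methoxy-1,4a-dimethyl-4,4a-dihydrophenanthren-2(3H)-one (single enantiomer as in the SMILES) | CC1=C2C=C(OC)c3ccc(Br)cc3[C@]2(C)CCC1=O
A4 | alternative 2 | 2,3-bis(bromomethyl)-1,4-dimethoxybenzene | COc1ccc(OC)c(CBr)c1CBr
A5 | alternative 2 | tert-butyl 3-(2-formyl-1,3-dimethylcyclohex-2-en-1-yl)prop-2-ynoate (single enantiomer as in the SMILES) | CC(C)(C)OC(=O)C#C[C@]1(C)CCCC(C)=C1C=O
A6 | alternative 2 | tert-butyl 3-(2-formyl-1,3-dimethylcyclohex-2-en-1-yl)-5,8-dimethoxy-1,4-dihydronaphthalene-2-carboxylate (single enantiomer as in the SMILES) | CC(C)(C)OC(=O)C1=C(Cc2c(OC)ccc(OC)c2C1)[C@]1(C)CCCC(C)=C1C=O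
A7 | alternative 3 | tert-butyl 5,6,8-trimethoxy-3-(3-oxoprop-1-en-2-yl)naphthalene-2-carboxylate | C=C(C=O)c1cc2c(OC)c(OC)cc(OC)c2cc1C(=O)OC(C)(C)C
A8 | alternative 3 | (E)-tert-butyl(dimethyl)[(2-methylbuta-1,3-dien-1-yl)oxy]silane | C=C/C(C)=C/O[Si](C)(C)C(C)(C)C
A9 | alternative 3 | tert-butyl 3-[2-(tert-butyldimethylsilyloxy)-1-formyl-3-methylcyclohex-3-en-1-yl]-5,6,8-trimethoxynaphthalene-2-carboxylate (endo-formyl isomer as in the SMILES) | CC1=CCC[C@@](C=O)(c2cc3c(OC)c(OC)cc(OC)c3cc2C(=O)OC(C)(C)C)[C@@H]1O[Si](C)(C)C(C)(C)C
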